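**Strategy.** The cyclohexene ring is read as a Diels–Alder adduct. Numbered from the quaternary carbon (C1) through the coumarin-bearing CH (C2), its C3=C4 double bond, the methyl on C4 para to C1 and the coumarin-3-yl group on C2 map onto a 1-(coumarin-3-yl)-3-methylbuta-1,3-diene and a 1,1-disubstituted dienophile. The key step is a catalytic enantioselective [4+2] cycloaddition of this dienylcoumarin with methacrolein. It closes the ring by forming the C1–C2 bond together with C5–C6 and sets both stereocentres. The formyl group is then methylenated, the vinyl group is joined by a Heck reaction to the same 3-bromocoumarin that gave the diene, and removal of two pivalates gives the target.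

Key step: step 6

Remark: the sense of induction in step 6 is taken from the accepted pre-transition-state model of the oxazaborolidinium catalyst with 2-substituted acroleins; should the opposite face be delivered, the (R)-catalyst is used under otherwise identical conditions.

**Step 1**
Reactants: 1 2-methoxyresorcinol (2-methoxybenzene-1,3-diol); 2 ethyl propiolate
Product: 4 7-hydroxy-8-methoxy-2H-chromen-2-one, via ethyl (Z)-3-(2,4-dihydroxy-3-methoxyphenyl)prop-2-enoate 3 (not isolated)
Conditions: ZnCl2, dioxane, 100 °C
Reagents that add atoms: none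
Why: Pechmann-type hydroarylation–lactonisation: the ZnCl2-activated propiolate is attacked by C4 of the resorcinol (ortho to one hydroxyl, para to the other; the two such positions are equivalent) and the flanking hydroxyl closes the lactone with loss of ethanol; no stereocentre is formed.

**Step 2**
Reactants: 4 7-hydroxy-8-methoxy-2H-chromen-2-one
Product: 5 8-methoxy-2-oxo-2H-chromen-7-yl pivalate (2,2-dimethylpropanoate)
Conditions: PivCl, Et3N, DMAP (cat.), CH2Cl2, 0 °C → rt
Reagents that add atoms: pivaloyl chloride, CC(C)(C)C(Cl)=O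
Why: DMAP-catalysed O-acylation of the only free hydroxyl; the pivalate shields the acidic phenol from bromine, from the Lewis acid of step 6 and from the palladium steps, and deactivates the benzo ring toward electrophiles.

**Step 3**
Reactants: 5 8-methoxy-2-oxo-2H-chromen-7-yl pivalate
Product: 7 3-bromo-8-methoxy-2-oxo-2H-chromen-7-yl pivalate, via trans-3,4-dibromo-8-methoxy-2-oxochroman-7-yl pivalate 6 (not isolated)
Conditions: Br2 (1.05 equiv), CH2Cl2, 0 °C → rt; then Et3N, 0 °C
Reagents that add atoms: bromine, BrBr
Why: Bromine addition–dehydrobromination: anti addition of Br2 to the C3=C4 double bond and E1cB loss of HBr (acidic C3–H, benzylic C4–Br) should give the 3-bromocoumarin, the acyloxy-substituted benzo ring being too deactivated to compete.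

**Step 4**
Reactants: 8 2-methylbut-1-en-3-yne; 9 pinacolborane
Product: 10 (E)-4,4,5,5-tetramethyl-2-(3-methylbuta-1,3-dien-1-yl)-1,3,2-dioxaborolane
Conditions: Cp2Zr(H)Cl (5 mol%), Et3N (10 mol%), neat, 60 °C
Reagents that add atoms: none
Why: Zirconium-catalysed hydroboration of a terminal alkyne: syn, anti-Markovnikov addition of H–B across the triple bond, which reacts far faster than the 1,1-disubstituted alkene, fixes the E geometry.

**Step 5**
Reactants: 7 3-bromo-8-methoxy-2-oxo-2H-chromen-7-yl pivalate; 10 (E)-dienylboronate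
Product: 11 8-methoxy-3-[(E)-3-methylbuta-1,3-dien-1-yl]-2-oxo-2H-chromen-7-yl pivalate
Conditions: Pd(dppf)Cl2 (5 mol%), K3PO4, dioxane/H2O (20:1), BHT (trace), 60 °C; used directly in step 6
Reagents that add atoms: none
Why: Suzuki–Miyaura coupling: oxidative addition of zerovalent palladium to the electron-poor C3–Br bond, transmetalation and reductive elimination proceed with retention of the E-alkenyl geometry, and the mild temperature limits self-cycloaddition of the diene.

**Step 6**
Reactants: 11 8-methoxy-3-[(E)-3-methylbuta-1,3-dien-1-yl]-2-oxo-2H-chromen-7-yl pivalate; 12 methacrolein (2-methylprop-2-enal)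
Product: 13 3-[(1R,6S)-6-formyl-3,6-dimethylcyclohex-2-en-1-yl]-8-methoxy-2-oxo-2H-chromen-7-yl pivalate
Conditions: (S)-3,3-diphenyl-1-(o-tolyl)tetrahydro-1H,3H-pyrrolo[1,2-c][1,3,2]oxazaborole (20 mol%), (CF3SO2)2NH (16 mol%), methacrolein (5 equiv), CH2Cl2, −78 → −40 °C
Reagents that add atoms: none
Why: Diels–Alder reaction: the N-protonated oxazaborolidine binds the formyl oxygen of s-trans methacrolein and lowers its LUMO, and the s-cis side-chain diene of 11 adds in a concerted, asynchronous [4+2] cycloaddition in which the CH2 terminus of the diene leads at the enal β-carbon. The closest known reaction type is the oxazaborolidinium-catalysed enantioselective Diels–Alder reaction of 2-substituted acroleins with acyclic dienes. The cyclohexene ring is closed by intermolecular [4+2] cycloaddition, which forms the bond between the coumarin-bearing diene terminus and the enal α-carbon (the future quaternary carbon) together with the CH2–CH2 bond. The quaternary centre is controlled by the catalyst, whose formyl C–H···O contact and flanking phenyl group should leave only the Re face of the enal α-carbon open (S in 13); the neighbouring CH follows from the E-diene geometry and an endo orientation of the boron-bound formyl group (formyl cis to the coumarinyl group, R in 13). The required "ortho/para" regioselectivity is secured because the 1-(coumarin-3-yl) and 3-methyl groups of the diene both place the largest HOMO coefficient on its CH2 terminus; the side-chain diene is preferred over the C4=C3–vinyl diene because C4 is the electron-poor β-carbon of the lactone, and cross- over self-cycloaddition is secured by the low temperature and the excess of activated dienophile.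

**Step 7**
Reactants: 13 3-[(1R,6S)-6-formyl-3,6-dimethylcyclohex-2-en-1-yl]-8-methoxy-2-oxo-2H-chromen-7-yl pivalate
Product: 14 3-[(1R,6R)-6-ethenyl-3,6-dimethylcyclohex-2-en-1-yl]-8-methoxy-2-oxo-2H-chromen-7-yl pivalate
Conditions: Zn, CH2Br2, TiCl4 (reagent pre-formed in THF, 0–5 °C); then 13, CH2Cl2, 0 °C → rt
Reagents that add atoms: dibromomethane, BrCBr
Why: Takai–Lombardo methylenation: the non-basic gem-dimetallic CH2 reagent olefinates hindered aldehydes chemoselectively in the presence of the aryl ester and the lactone, and the α-quaternary centre cannot epimerise.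

**Step 8**
Reactants: 14 3-[(1R,6R)-6-ethenyl-3,6-dimethylcyclohex-2-en-1-yl]-8-methoxy-2-oxo-2H-chromen-7-yl pivalate; 7 3-bromo-8-methoxy-2-oxo-2H-chromen-7-yl pivalate
Product: 15 3-[(E)-2-[(1R,2R)-1,4-dimethyl-2-[8-methoxy-2-oxo-7-(pivaloyloxy)-2H-chromen-3-yl]cyclohex-3-en-1-yl]ethenyl]-8-methoxy-2-oxo-2H-chromen-7-yl pivalate
Conditions: Pd(OAc)2 (5 mol%), P(o-tol)3 (12 mol%), Et3N, DMF, 90 °C
Reagents that add atoms: none
Why: Mizoroki–Heck reaction: the alkenylpalladium species formed from 7 inserts the monosubstituted alkene with palladium on the internal carbon, and syn β-hydride elimination, possible only toward the CH2 carbon because the adjacent carbon is quaternary, should give the E-alkene without migration; the trisubstituted ring alkene is inert.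

**Step 9**
Reactants: 15 bis-pivalate
Product: 16 7-hydroxy-3-[(E)-2-[(1R,2R)-2-(7-hydroxy-8-methoxy-2-oxo-2H-chromen-3-yl)-1,4-dimethylcyclohex-3-en-1-yl]ethenyl]-8-methoxy-2H-chromen-2-one
Conditions: K2CO3 (2.5 equiv), MeOH, 0 °C → rt; then 1 M HCl to pH 3
Reagents that add atoms: none
Why: Base-mediated transesterification (methanolysis) of the two activated aryl pivalates; the coumarin lactones survive or re-close on acidification, and neither stereocentre carries a hydrogen acidic enough to epimerise.

**Compound list**
1 | 2-methoxyresorcinol (2-methoxybenzene-1,3-diol) | COc1c(O)cccc1O | starting material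
2 | ethyl propiolate | C#CC(=O)OCC | starting material
3 | ethyl (Z)-3-(2,4-dihydroxy-3-methoxyphenyl)prop-2-enoate | CCOC(=O)/C=C\c1ccc(O)c(OC)c1O | intermediate (not isolated)
4 | 7-hydroxy-8-methoxy-2H-chromen-2-one | COc1c(O)ccc2ccc(=O)oc12 | intermediate
5 | 8-methoxy-2-oxo-2H-chromen-7-yl pivalate | COc1c(OC(=O)C(C)(C)C)ccc2ccc(=O)oc12 | intermediate
6 | trans-3,4-dibromo-8-methoxy-2-oxochroman-7-yl pivalate (racemic, one enantiomer drawn) | O=C1Oc2c(OC)c(OC(=O)C(C)(C)C)ccc2[C@H](Br)[C@H]1Br | intermediate (not isolated)
7 | 3-bromo-8-methoxy-2-oxo-2H-chromen-7-yl pivalate | COc1c(OC(=O)C(C)(C)C)ccc2cc(Br)c(=O)oc12 | intermediate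
8 | 2-methylbut-1-en-3-yne | CC(=C)C#C | starting material
9 | pinacolborane (4,4,5,5-tetramethyl-1,3,2-dioxaborolane) | CC1(C)OBOC1(C)C | starting material
10 | (E)-4,4,5,5-tetramethyl-2-(3-methylbuta-1,3-dien-1-yl)-1,3,2-dioxaborolane | CC(=C)/C=C/B1OC(C)(C)C(C)(C)O1 | intermediate
11 | 8-methoxy-3-[(E)-3-methylbuta-1,3-dien-1-yl]-2-oxo-2H-chromen-7-yl pivalate | COc1c(OC(=O)C(C)(C)C)ccc2cc(/C=C/C(C)=C)c(=O)oc12 | intermediate
12 | methacrolein (2-methylprop-2-enal) | CC(=C)C=O | starting material
13 | 3-[(1R,6S)-6-formyl-3,6-dimethylcyclohex-2-en-1-yl]-8-methoxy-2-oxo-2H-chromen-7-yl pivalate (formyl cis to the coumarinyl group) | O=C[C@@]1(C)CCC(C)=C[C@H]1c1cc2ccc(OC(=O)C(C)(C)C)c(OC)c2oc1=O | intermediate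
14 | 3-[(1R,6R)-6-ethenyl-3,6-dimethylcyclohex-2-en-1-yl]-8-methoxy-2-oxo-2H-chromen-7-yl pivalate | C=C[C@@]1(C)CCC(C)=C[C@H]1c1cc2ccc(OC(=O)C(C)(C)C)c(OC)c2oc1=O | intermediate
15 | 3-[(E)-2-[(1R,2R)-1,4-dimethyl-2-[8-methoxy-2-oxo-7-(pivaloyloxy)-2H-chromen-3-yl]cyclohex-3-en-1-yl]ethenyl]-8-methoxy-2-oxo-2H-chromen-7-yl pivalate | COc1c(OC(=O)C(C)(C)C)ccc2cc(/C=C/[C@@]3(C)CCC(C)=C[C@H]3c3cc4ccc(OC(=O)C(C)(C)C)c(OC)c4oc3=O)c(=O)oc12 | intermediate
16 | 7-hydroxy-3-[(E)-2-[(1R,2R)-2-(7-hydroxy-8-methoxy-2-oxo-2H-chromen-3-yl)-1,4-dimethylcyclohex-3-en-1-yl]ethenyl]-8-methoxy-2H-chromen-2-one | COc1c(O)ccc2cc(/C=C/[C@@]3(C)CCC(C)=C[C@H]3c3cc4ccc(O)c(OC)c4oc3=O)c(=O)oc12 | target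

**Total step count:** 9. **Longest linear sequence:** 8 steps (steps 1, 2, 3, 5, 6, 7, 8, 9; step 4 is a side branch).

**Steps most likely to fail**

1. Step 6. The α-methyl dienophile may erode endo/exo or facial discrimination, the lactone and ester carbonyls may sequester the boron Lewis acid, and traces of acid may oligomerise the diene. The fallback sets out from 11 and uses its thermal [4+2] homodimerisation (toluene, 100 °C, BHT). The isopropenyl double bond of a second molecule of 11 serves as the dienophile with its butadienyl residue endo, so the same ring-closing bonds form and the second coumarin arrives in the same operation. This should give 15 as a racemate together with its enantiomer, the (1S,2S)-bis-pivalate F1. Preparative HPLC on amylose tris(3,5-dimethylphenylcarbamate) separates the two, and the route is rejoined at 15, with steps 7 and 8 bypassed.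

2. Step 8. Migratory insertion at the neopentyl-type vinyl group may be slow, so that reductive debromination or homocoupling of the bromide takes over. The fallback sets out from 13 and reverses the polarity of the coupling. A Takai-type boryl-olefination of the aldehyde (Cl2CHBpin, CrCl2, LiI, THF, rt) should give the (E)-alkenylboronate, 3-[(1R,6R)-3,6-dimethyl-6-[(E)-2-(4,4,5,5-tetramethyl-1,3,2-dioxaborolan-2-yl)ethenyl]cyclohex-2-en-1-yl]-8-methoxy-2-oxo-2H-chromen-7-yl pivalate F2. This is joined to bromide 7 by Suzuki–Miyaura coupling under the conditions of step 5, and the route is rejoined at 15.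

3. Step 5. The diene may undergo self-cycloaddition as it forms at the coupling temperature, and the pivalate may be hydrolysed in the basic aqueous medium. The fallback sets out from 7 and carries the diene in masked form. A Heck reaction of 7 with 2-methylbut-3-en-2-ol (Pd(OAc)2, P(o-tol)3, Et3N, DMF, 90 °C) should give the storable tertiary allylic alcohol, 3-[(E)-3-hydroxy-3-methylbut-1-en-1-yl]-8-methoxy-2-oxo-2H-chromen-7-yl pivalate F3. Acid-catalysed dehydration (camphorsulfonic acid cat., toluene, 4 Å molecular sieves, 40 °C) immediately before step 6 then rejoins the route at 11.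

**Further compounds**
F1 | step 6 | 3-[(E)-2-[(1S,2S)-1,4-dimethyl-2-[8-methoxy-2-oxo-7-(pivaloyloxy)-2H-chromen-3-yl]cyclohex-3-en-1-yl]ethenyl]-8-methoxy-2-oxo-2H-chromen-7-yl pivalate (enantiomer of 15) | COc1c(OC(=O)C(C)(C)C)ccc2cc(/C=C/[C@]3(C)CCC(C)=C[C@@H]3c3cc4ccc(OC(=O)C(C)(C)C)c(OC)c4oc3=O)c(=O)oc12
F2 | step 8 | 3-[(1R,6R)-3,6-dimethyl-6-[(E)-2-(4,4,5,5-tetramethyl-1,3,2-dioxaborolan-2-yl)ethenyl]cyclohex-2-en-1-yl]-8-methoxy-2-oxo-2H-chromen-7-yl pivalate | CC1(C)OB(/C=C/[C@@]2(C)CCC(C)=C[C@H]2c2cc3ccc(OC(=O)C(C)(C)C)c(OC)c3oc2=O)OC1(C)C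
F3 | step 5 | 3-[(E)-3-hydroxy-3-methylbut-1-en-1-yl]-8-methoxy-2-oxo-2H-chromen-7-yl pivalate | COc1c(OC(=O)C(C)(C)C)ccc2cc(/C=C/C(C)(C)O)c(=O)oc12
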